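Decalin positions carry labdane numbers (C10 = angular-methyl carbon, C5 = ring-fusion CH, C4 = gem-dimethyl carbon; α = face opposite the C10 methyl). The target is 6β-acetoxy-9α-hydroxy-8α-methyl on a trans-decalin, with a 2-(2-oxo-2,5-dihydrofuran-3-yl)ethyl chain at C9β.
Retrosynthesis: cut C12–C13 (B-alkyl Suzuki coupling), then C9–C11 (vinyl addition to a C9 ketone), then the C1–O bond (deoxygenation), and last ring A at C4–C5 and C1–C10.
Enabling feature: ring B is a 2,6-dimethylcyclohexanone (C9 carbonyl between C8 and C10) oxygenated at C6. Its C5=C10 enone is therefore a radical acceptor whose enolate carbon is C10, and C1–C4 with the gem-dimethyl group map onto 4-methylpent-4-enal.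
Forward: ring B is made first from a symmetric quinone monoketal, ring A is annulated onto it in one operation, C1 is deoxygenated, and the side chain is joined last.
Stereochemistry: a ligand-controlled desymmetrising conjugate reduction sets C8; C8 directs the C6 carbinol (cis); the 6α-silyloxy group directs radical attack at C5; the chair aldol sets C10 (trans fusion). C9 comes from equatorial vinyl addition, and C6 is finally inverted by oxidation and α-face hydride reduction.

Key step: step 7

Assumption: 4-methoxy-3,5-dimethylphenol and 3-bromofuran-2(5H)-one are taken as catalogue compounds (otherwise one step each, by Dakin oxidation of 4-methoxy-3,5-dimethylbenzaldehyde and by bromination–dehydrobromination of furan-2(5H)-one).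

Step 1
Reactants: 1 4-methoxy-3,5-dimethylphenol
Product: 2 4,4-dimethoxy-3,5-dimethylcyclohexa-2,5-dien-1-one
Conditions: PhI(OAc)2 (1.1 equiv), MeOH, 0 °C → rt
Reagents that add atoms: methanol, CO
Why: Hypervalent-iodine oxidative dearomatisation of a p-methoxyphenol in methanol traps the phenoxonium ion at the methoxy-bearing carbon and gives the symmetric quinone monoketal in which the future C9 carbonyl is masked.

Step 2
Reactants: 2 4,4-dimethoxy-3,5-dimethylcyclohexa-2,5-dien-1-one
Product: 4 (5R)-4,4-dimethoxy-3,5-dimethylcyclohex-2-en-1-one, via silyl dienol ether 3 (not isolated)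
Conditions: Cu(OAc)2·H2O (3 mol %), (S)-DTBM-SEGPHOS (3.3 mol %), (EtO)2MeSiH (1.2 equiv), toluene, 0 °C; then 1 M aq. NaOH/THF, 0 °C
Reagents that add atoms: none
Why: Copper hydride asymmetric 1,4-reduction of a β,β-disubstituted cyclic enone delivers hydride under ligand control to one enantiotopic face of a β-carbon and sets the future C8 methyl centre as (5R), while the silyl dienol ether 3 formed on turnover shields the second enone from over-reduction until work-up; the ligand antipode is assigned by analogy with simple 3-methylcyclohexenones and is to be confirmed by correlation.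

Step 3
Reactants: 4 (5R)-4,4-dimethoxy-3,5-dimethylcyclohex-2-en-1-one
Product: 5 (1S,5R)-4,4-dimethoxy-3,5-dimethylcyclohex-2-en-1-ol
Conditions: NaBH4, CeCl3·7H2O, MeOH, −78 °C
Reagents that add atoms: none
Why: Luche 1,2-reduction in which hydride should add to the carbonyl face opposite the C5 methyl group and give the cis alcohol, the trans isomer being removed by chromatography because this carbinol later fixes the absolute sense of the annulation.

Step 4
Reactants: 5 (1S,5R)-4,4-dimethoxy-3,5-dimethylcyclohex-2-en-1-ol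
Product: 6 tert-butyl{[(1S,5R)-4,4-dimethoxy-3,5-dimethylcyclohex-2-en-1-yl]oxy}dimethylsilane
Conditions: TBSCl, imidazole, DMF, rt
Reagents that add atoms: tert-butyldimethylsilyl chloride, CC(C)(C)[Si](C)(C)Cl
Why: Imidazole-promoted silylation of a secondary allylic alcohol proceeds under basic conditions that leave the acid-labile allylic ketal untouched.

Step 5
Reactants: 6 tert-butyl{[(1S,5R)-4,4-dimethoxy-3,5-dimethylcyclohex-2-en-1-yl]oxy}dimethylsilane
Product: 7 (4S,6R)-4-(tert-butyldimethylsilyloxy)-2,6-dimethylcyclohex-2-en-1-one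
Conditions: PPTS (0.1 equiv), acetone/H2O (10:1), rt
Reagents that add atoms: water, O
Why: Mild acid-catalysed ketal hydrolysis unmasks the carbonyl between the two methyl-bearing carbons and gives the conjugated 2-methyl enone (cis 4-silyloxy/6-methyl), conditions under which a secondary TBS ether and the α′ centre should survive.

Step 6
Reactants: 8 2-methylprop-2-en-1-ol; 9 ethyl vinyl ether
Product: 11 4-methylpent-4-enal, via 2-methylallyl vinyl ether 10 (not isolated)
Conditions: Pd(OAc)2 (1 mol %), 1,10-phenanthroline (1 mol %), 9 as solvent, rt; filter, remove excess 9; neat, sealed tube, 150 °C; distil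
Reagents that add atoms: none
Why: Palladium(II)-catalysed transfer vinylation followed by thermal Claisen rearrangement of the allyl vinyl ether gives the γ,δ-unsaturated aldehyde carrying the 1,1-disubstituted alkene needed for Markovnikov hydrogen-atom transfer.

Step 7
Reactants: 7 (4S,6R)-4-(tert-butyldimethylsilyloxy)-2,6-dimethylcyclohex-2-en-1-one; 11 4-methylpent-4-enal
Product: 13 6α-(tert-butyldimethylsilyloxy)-1α-hydroxy-4,4,8α,10β-tetramethyl-5α-decalin-9-one, via iron(III) enolate 12 (not isolated)
Conditions: Fe(acac)3 (0.3 equiv), PhSiH3 (2.5 equiv), 11 (3 equiv, added in portions), EtOH/ethylene glycol (5:1), 0 °C → rt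
Reagents that add atoms: none
Why: Fe(acac)3 and the silane generate an iron hydride that transfers a hydrogen atom to the electron-rich 1,1-disubstituted alkene of 11 (Markovnikov, in preference to the electron-poor enone), the tertiary C4 radical adds to C5 of 7 (Giese addition), the α-keto radical is reduced to the iron(III) enolate 12 (radical–polar crossover), and this enolate attacks the tethered aldehyde to form C1–C10. The closest known reaction type is the iron-hydride HAT-initiated conjugate addition–aldol annulation of a 2-methylcycloalkenone with an unsaturated aldehyde, which gives hydroxylated trans-decalins with an angular methyl group. Ring A closes by a 6-(enolexo)-exo-trig aldol addition through a chair-like transition state. C5 is set by approach of the radical to the β face, anti to the adjacent 6α-silyloxy group (the C8 methyl lies on the same α face); C10 is set by the chair closure with the C5 side chain equatorial, which places the angular methyl axial and anti to H5 (trans fusion); the C1 carbinol is expected axial, anti to that methyl, and its configuration is immaterial because the oxygen is removed. The step needs β-face attack at C5 and hydrogen-atom transfer to the donor alkene only, and the silyloxy substituent next to the reacting carbon and the polarity difference between the two alkenes should secure both.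

Step 8
Reactants: 13 6α-(tert-butyldimethylsilyloxy)-1α-hydroxy-4,4,8α,10β-tetramethyl-5α-decalin-9-one
Product: 14 O-[6α-(tert-butyldimethylsilyloxy)-4,4,8α,10β-tetramethyl-9-oxo-5α-decalin-1α-yl] 1H-imidazole-1-carbothioate
Conditions: 1,1'-thiocarbonyldiimidazole (3 equiv), DMAP (0.2 equiv), ClCH2CH2Cl, 70 °C
Reagents that add atoms: 1,1'-thiocarbonyldiimidazole, S=C(n1ccnc1)n1ccnc1
Why: Thioacylation of the hindered secondary alcohol under neutral conditions prepares the Barton–McCombie substrate without forming the alkoxide that could open ring A by retro-aldol cleavage.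

Step 9
Reactants: 14 O-[6α-(tert-butyldimethylsilyloxy)-4,4,8α,10β-tetramethyl-9-oxo-5α-decalin-1α-yl] 1H-imidazole-1-carbothioate
Product: 15 6α-(tert-butyldimethylsilyloxy)-4,4,8α,10β-tetramethyl-5α-decalin-9-one
Conditions: Bu3SnH (3 equiv), AIBN (0.2 equiv), toluene, 100 °C
Reagents that add atoms: none
Why: Barton–McCombie deoxygenation: the stannyl radical adds to the thiocarbonyl group, the C1–O bond fragments, and the secondary C1 radical is quenched by excess tin hydride faster than a 1,2-acyl shift can occur, while C8 stays α because the equatorial methyl is the thermodynamic epimer of this ketone.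

Step 10
Reactants: 15 6α-(tert-butyldimethylsilyloxy)-4,4,8α,10β-tetramethyl-5α-decalin-9-one
Product: 16 6α-(tert-butyldimethylsilyloxy)-4,4,8α,10β-tetramethyl-9β-vinyl-5α-decalin-9α-ol
Conditions: CH2=CHMgBr (3 equiv), LaCl3·2LiCl (0.3 equiv), THF, −20 → 0 °C; aq. NH4Cl
Reagents that add atoms: vinylmagnesium bromide, C=C[Mg]Br
Why: Lanthanum-promoted Grignard 1,2-addition suppresses enolisation, and equatorial (β-face) attack trans to the C8 methyl, away from the axial hydrogens at C1, C5 and C7 on the α face, should give the axial 9α alcohol as is usual for 2,2,6-trisubstituted cyclohexanones.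

Step 11
Reactants: 16 6α-(tert-butyldimethylsilyloxy)-4,4,8α,10β-tetramethyl-9β-vinyl-5α-decalin-9α-ol
Product: 17 4,4,8α,10β-tetramethyl-9β-vinyl-5α-decalin-6α,9α-diol
Conditions: TBAF (2 equiv), THF, 40 °C; aq. NH4Cl
Reagents that add atoms: none
Why: Fluoride-mediated cleavage of the secondary silyl ether frees the C6 hydroxyl without affecting the tertiary allylic alcohol.

Step 12
Reactants: 17 4,4,8α,10β-tetramethyl-9β-vinyl-5α-decalin-6α,9α-diol
Product: 18 9α-hydroxy-4,4,8α,10β-tetramethyl-9β-vinyl-5α-decalin-6-one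
Conditions: Dess–Martin periodinane (1.3 equiv), NaHCO3, CH2Cl2, 0 °C → rt
Reagents that add atoms: none
Why: Dess–Martin oxidation converts only the secondary alcohol, and the buffered, chromium-free conditions avoid oxidative transposition of the tertiary allylic alcohol and epimerisation at C5.

Step 13
Reactants: 18 9α-hydroxy-4,4,8α,10β-tetramethyl-9β-vinyl-5α-decalin-6-one
Product: 19 4,4,8α,10β-tetramethyl-9β-vinyl-5α-decalin-6β,9α-diol
Conditions: NaBH4, MeOH, 0 °C → rt
Reagents that add atoms: none
Why: Borohydride reduction in which the β face of the C6 carbonyl is blocked by the syn-axial methyl groups at C4 and C10, so hydride should enter from the α face and give the axial 6β alcohol.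

Step 14
Reactants: 19 4,4,8α,10β-tetramethyl-9β-vinyl-5α-decalin-6β,9α-diol
Product: 20 9α-hydroxy-4,4,8α,10β-tetramethyl-9β-vinyl-5α-decalin-6β-yl acetate
Conditions: Ac2O, Et3N, DMAP (0.3 equiv), CH2Cl2, rt → 40 °C
Reagents that add atoms: acetic anhydride, CC(=O)OC(C)=O
Why: DMAP-catalysed acetylation should esterify the hindered secondary 6β-hydroxyl while the tertiary C9 hydroxyl remains free.

Step 15
Reactants: 20 9α-hydroxy-4,4,8α,10β-tetramethyl-9β-vinyl-5α-decalin-6β-yl acetate; 21 3-bromofuran-2(5H)-one
Product: 23 6β-acetoxy-9α-hydroxylabd-13-en-16,15-olide, via B-alkyl-9-BBN 22 (not isolated)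
Conditions: 9-BBN (3 equiv), THF, rt → 50 °C; then H2O, 21, Pd(dppf)Cl2 (10 mol %), AsPh3 (10 mol %), Cs2CO3, DMF, rt
Reagents that add atoms: none
Why: Anti-Markovnikov hydroboration of the terminal vinyl group followed by B-alkyl Suzuki–Miyaura coupling with the α-bromo unsaturated lactone forms C12–C13 and delivers the α-substituted butenolide, with mild base at room temperature to spare the acetate and the lactone.

Compound list
1 | 4-methoxy-3,5-dimethylphenol | COc1c(C)cc(O)cc1C | starting material
2 | 4,4-dimethoxy-3,5-dimethylcyclohexa-2,5-dien-1-one | COC1(OC)C(C)=CC(=O)C=C1C | intermediate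
3 | {[(3R)-4,4-dimethoxy-3,5-dimethylcyclohexa-1,5-dien-1-yl]oxy}diethoxy(methyl)silane (silyl dienol ether) | CCO[Si](C)(OCC)OC1=C[C@@H](C)C(OC)(OC)C(C)=C1 | intermediate (not isolated)
4 | (5R)-4,4-dimethoxy-3,5-dimethylcyclohex-2-en-1-one | O=C1C=C(C)C(OC)(OC)[C@H](C)C1 | intermediate
5 | (1S,5R)-4,4-dimethoxy-3,5-dimethylcyclohex-2-en-1-ol (cis) | O[C@@H]1C=C(C)C(OC)(OC)[C@H](C)C1 | intermediate
6 | tert-butyl{[(1S,5R)-4,4-dimethoxy-3,5-dimethylcyclohex-2-en-1-yl]oxy}dimethylsilane | CC(C)(C)[Si](C)(C)O[C@@H]1C=C(C)C(OC)(OC)[C@H](C)C1 | intermediate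
7 | (4S,6R)-4-(tert-butyldimethylsilyloxy)-2,6-dimethylcyclohex-2-en-1-one (cis) | CC(C)(C)[Si](C)(C)O[C@H]1C[C@@H](C)C(=O)C(C)=C1 | intermediate
8 | 2-methylprop-2-en-1-ol | CC(=C)CO | starting material
9 | ethyl vinyl ether | CCOC=C | starting material
10 | 3-(ethenyloxy)-2-methylprop-1-ene (2-methylallyl vinyl ether) | CC(=C)COC=C | intermediate (not isolated)
11 | 4-methylpent-4-enal | CC(=C)CCC=O | intermediate
12 | iron(III) enolate of the C5 adduct, drawn as the enolate anion: C9–C10 enolate of 6α-silyloxy-8α,10-dimethyl-5β-(2-methyl-5-oxopentan-2-yl)cyclohexan-9-one | CC(C)(C)[Si](C)(C)O[C@H]1C[C@@H](C)C([O-])=C(C)[C@@H]1C(C)(C)CCC=O | intermediate (not isolated)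
13 | 6α-(tert-butyldimethylsilyloxy)-1α-hydroxy-4,4,8α,10β-tetramethyl-5α-decalin-9-one (1S,5S,6S,8R,10R) | CC(C)(C)[Si](C)(C)O[C@H]1C[C@@H](C)C(=O)[C@@]2(C)[C@@H](O)CCC(C)(C)[C@H]12 | intermediate
14 | O-[6α-(tert-butyldimethylsilyloxy)-4,4,8α,10β-tetramethyl-9-oxo-5α-decalin-1α-yl] 1H-imidazole-1-carbothioate | CC(C)(C)[Si](C)(C)O[C@H]1C[C@@H](C)C(=O)[C@@]2(C)[C@@H](OC(=S)n3ccnc3)CCC(C)(C)[C@H]12 | intermediate
15 | 6α-(tert-butyldimethylsilyloxy)-4,4,8α,10β-tetramethyl-5α-decalin-9-one (5S,6S,8R,10S) | CC(C)(C)[Si](C)(C)O[C@H]1C[C@@H](C)C(=O)[C@@]2(C)CCCC(C)(C)[C@H]12 | intermediate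
16 | 6α-(tert-butyldimethylsilyloxy)-4,4,8α,10β-tetramethyl-9β-vinyl-5α-decalin-9α-ol | CC(C)(C)[Si](C)(C)O[C@H]1C[C@@H](C)[C@](O)(C=C)[C@@]2(C)CCCC(C)(C)[C@H]12 | intermediate
17 | 4,4,8α,10β-tetramethyl-9β-vinyl-5α-decalin-6α,9α-diol | O[C@H]1C[C@@H](C)[C@](O)(C=C)[C@@]2(C)CCCC(C)(C)[C@H]12 | intermediate
18 | 9α-hydroxy-4,4,8α,10β-tetramethyl-9β-vinyl-5α-decalin-6-one | O=C1C[C@@H](C)[C@](O)(C=C)[C@@]2(C)CCCC(C)(C)[C@H]12 | intermediate
19 | 4,4,8α,10β-tetramethyl-9β-vinyl-5α-decalin-6β,9α-diol | O[C@@H]1C[C@@H](C)[C@](O)(C=C)[C@@]2(C)CCCC(C)(C)[C@H]12 | intermediate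
20 | 9α-hydroxy-4,4,8α,10β-tetramethyl-9β-vinyl-5α-decalin-6β-yl acetate | CC(=O)O[C@@H]1C[C@@H](C)[C@](O)(C=C)[C@@]2(C)CCCC(C)(C)[C@H]12 | intermediate
21 | 3-bromofuran-2(5H)-one | O=C1OCC=C1Br | starting material
22 | 9-[2-(6β-acetoxy-9α-hydroxy-4,4,8α,10β-tetramethyl-5α-decalin-9β-yl)ethyl]-9-borabicyclo[3.3.1]nonane | CC(=O)O[C@@H]1C[C@@H](C)[C@](O)(CCB3C4CCCC3CCC4)[C@@]2(C)CCCC(C)(C)[C@H]12 | intermediate (not isolated)
23 | 6β-acetoxy-9α-hydroxylabd-13-en-16,15-olide; 3-[2-(6β-acetoxy-9α-hydroxy-4,4,8α,10β-tetramethyl-5α-decalin-9β-yl)ethyl]furan-2(5H)-one (5S,6R,8R,9R,10S) | CC(=O)O[C@@H]1C[C@@H](C)[C@](O)(CCC2=CCOC2=O)[C@@]2(C)CCCC(C)(C)[C@H]12 | target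

Total step count: 15. Longest linear sequence: 14 (steps 1–5 and 7–15; step 6 is the one-step side branch).

Steps most likely to fail

Step 7. The tertiary radical may be reduced before it adds to the crowded C5, it may add with poor facial discrimination, or the iron enolate may be protonated before ring A closes.

Step 2. Enantioface selection at the hindered β-carbon next to the ketal may be insufficient or of the unexpected sense, and the second enone may be over-reduced. The fallback replaces desymmetrisation by resolution; it sets out from 2 and comes back at 5. Non-selective conjugate reduction with an achiral copper hydride ([(Ph3P)CuH]6 cat., (EtO)2MeSiH, toluene; aq. NaOH) should give racemic 4,4-dimethoxy-3,5-dimethylcyclohex-2-en-1-one F1. Luche reduction should give racemic cis-4,4-dimethoxy-3,5-dimethylcyclohex-2-en-1-ol F2. Lipase-catalysed acylation (Burkholderia cepacia lipase, vinyl acetate, MTBE, rt), run past half conversion, should convert the (1R,5S) enantiomer into (1R,5S)-4,4-dimethoxy-3,5-dimethylcyclohex-2-en-1-yl acetate F3 and leave the (1S,5R) alcohol 5, which is separated by chromatography.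

Step 15. The bromobutenolide or the product lactone may be opened or isomerised by the aqueous base, the acetate may be cleaved, or transmetallation of the hydroxyl-bearing alkylborane may be slow. The fallback forms C12–C13 by enolate alkylation and introduces the ring double bond afterwards; it sets out from 22 and comes back at 23. Oxidative work-up of 22 (NaBO3·4H2O, THF/H2O, rt) should give 9α-hydroxy-9β-(2-hydroxyethyl)-4,4,8α,10β-tetramethyl-5α-decalin-6β-yl acetate F4. Appel iodination (I2, PPh3, imidazole, CH2Cl2, 0 °C) should give 9α-hydroxy-9β-(2-iodoethyl)-4,4,8α,10β-tetramethyl-5α-decalin-6β-yl acetate F5. Alkylation of the lithium enolate of 3-(phenylsulfanyl)oxolan-2-one (LiHMDS, THF/HMPA, −78 → 0 °C, excess enolate) should give 9α-hydroxy-4,4,8α,10β-tetramethyl-9β-{2-[2-oxo-3-(phenylsulfanyl)oxolan-3-yl]ethyl}-5α-decalin-6β-yl acetate F6. Oxidation (mCPBA, CH2Cl2, −78 °C) should give the sulfoxide 9α-hydroxy-4,4,8α,10β-tetramethyl-9β-{2-[2-oxo-3-(phenylsulfinyl)oxolan-3-yl]ethyl}-5α-decalin-6β-yl acetate F7, and thermal syn-elimination toward the ring methylene (toluene, 110 °C) should give 23.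

Further compounds
F1 | step 2 | racemic 4,4-dimethoxy-3,5-dimethylcyclohex-2-en-1-one | CC1CC(=O)C=C(C)C1(OC)OC
F2 | step 2 | racemic cis-(1S*,5R*)-4,4-dimethoxy-3,5-dimethylcyclohex-2-en-1-ol | OC1C=C(C)C(OC)(OC)C(C)C1
F3 | step 2 | (1R,5S)-4,4-dimethoxy-3,5-dimethylcyclohex-2-en-1-yl acetate | CC(=O)O[C@H]1C=C(C)C(OC)(OC)[C@@H](C)C1
F4 | step 15 | 9α-hydroxy-9β-(2-hydroxyethyl)-4,4,8α,10β-tetramethyl-5α-decalin-6β-yl acetate | CC(=O)O[C@@H]1C[C@@H](C)[C@](O)(CCO)[C@@]2(C)CCCC(C)(C)[C@H]12
F5 | step 15 | 9α-hydroxy-9β-(2-iodoethyl)-4,4,8α,10β-tetramethyl-5α-decalin-6β-yl acetate | CC(=O)O[C@@H]1C[C@@H](C)[C@](O)(CCI)[C@@]2(C)CCCC(C)(C)[C@H]12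
F6 | step 15 | 9α-hydroxy-4,4,8α,10β-tetramethyl-9β-{2-[2-oxo-3-(phenylsulfanyl)oxolan-3-yl]ethyl}-5α-decalin-6β-yl acetate | CC(=O)O[C@@H]1C[C@@H](C)[C@](O)(CCC3(Sc4ccccc4)CCOC3=O)[C@@]2(C)CCCC(C)(C)[C@H]12
F7 | step 15 | 9α-hydroxy-4,4,8α,10β-tetramethyl-9β-{2-[2-oxo-3-(phenylsulfinyl)oxolan-3-yl]ethyl}-5α-decalin-6β-yl acetate | CC(=O)O[C@@H]1C[C@@H](C)[C@](O)(CCC3(S(=O)c4ccccc4)CCOC3=O)[C@@]2(C)CCCC(C)(C)[C@H]12
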